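**Assumption:** the isopentyl group is 3-methylbutyl. (R)-3-Bromo-2-methylpropan-1-ol and (R)-glycidol are taken as commercial single enantiomers.

## Retrosynthetic overview
1. The 3-methyltetronic acid is closed last, by Lacey–Dieckmann cyclisation of an (S)-α-propionyloxy ester made from an α-hydroxy ester.
2. The (E,E)-diene comes from a Negishi coupling of an (E)-vinyl iodide carrying the N-isopentyl pyrrolinone with an (E)-alkenylzirconium made from a chiral terminal alkyne.
3. The pyrrolinone is made early, by dearomatising a simple 3-alkylfuran (from 3-bromofuran) with ¹O₂, amine exchange and ionic hydrogenation in one pot. This is the central bold step.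
4. The alkyne fragment comes from a chiral-pool bromo-alcohol, which sets the C8 methyl stereocentre.
5. The Z-trisubstituted alkene comes from Pd-catalysed methylation of a gem-dibromoalkene. C5 (S) comes from opening (R)-glycidol with the resulting Z-alkenyl Grignard under Cu catalysis.

## Forward route

**Step 1**
Reactants: 1 (3-bromofuran), 2 (5-iodopent-1-yne)
Product: 3 (3-(pent-4-yn-1-yl)furan)
Conditions: Zn dust, LiCl, THF, 40 °C to make the alkylzinc; then 3-bromofuran, Pd-PEPPSI-IPr (2 mol%), THF, 25 °C.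
Reagents that add atoms: none
Why: Negishi sp³–sp² coupling of an in situ alkylzinc iodide with a cheap heteroaryl bromide; the terminal alkyne is untouched; no stereocentres.

**Step 2**
Reactants: 3
Product: 4 (3-[(4E)-5-iodo-4-methylpent-4-en-1-yl]furan)
Conditions: Me₃Al, Cp₂ZrCl₂ (20 mol%), (CH₂Cl)₂, 23 °C, 20 h; then I₂, THF, –30 °C.
Reagents that add atoms: trimethylaluminium C[Al](C)C (CH₃); iodine II (I)
Why: Negishi Zr-catalysed methylalumination is a syn carbometalation, so Me sits cis to Al; iodinolysis gives the (E)-trisubstituted vinyl iodide that becomes the C11=C12 bond of the diene.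

**Step 3**
Reactants: 4, 5 (3-methylbutylamine)
Product: 8 (pyrrolinone vinyl iodide), via in-situ intermediates 6 and 7
Conditions: one pot, three stages. (i) O₂, Rose Bengal (1 mol%), iPr₂NEt (3 equiv), visible light, CH₂Cl₂, –78 °C. (ii) 5 (1.5 equiv), 4 Å MS, 0 °C to 23 °C, 12 h. (iii) Et₃SiH (5 equiv), then TFA (30 equiv), 0 °C to 23 °C.
Reagents that add atoms: dioxygen O=O (supplies the lactam C=O oxygen); amine 5 is listed as a reactant
Why: Singlet-oxygen [4+2] cycloaddition dearomatises the furan to an endoperoxide. Base-induced Kornblum–DeLaMare opening removes the less hindered α-H, giving the 4-alkyl-5-hydroxybutenolide 6. The amine converts this to the N-acyl hemiaminal 7 (hydroxylactam). Et₃SiH/TFA reduces the N-acyliminium ion to put CH₂ next to the substituted carbon, giving 8. No stereocentre is formed, because C5 of the lactam is CH₂. Proposed new method: this telescoped furan-to-3-pyrrolin-2-one conversion on a vinyl iodide substrate. The mechanism is a Kernan–Faulkner photooxygenation, then aminolysis of a γ-hydroxybutenolide to a γ-hydroxylactam (as in mucochloric-acid chemistry), then Et₃SiH/TFA ionic hydrogenation of a hydroxylactam. The vinyl iodide is inert to ¹O₂ at –78 °C compared with the furan.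

**Step 4**
Reactants: 9 ((2R)-3-bromo-2-methylpropan-1-ol)
Product: 10 (TBS ether of 9)
Conditions: TBSCl, imidazole, DMF, 0 °C to 23 °C.
Reagents that add atoms: TBSCl CC(C)(C)[Si](C)(C)Cl
Why: Silyl protection; the stereocentre is untouched.

**Step 5**
Reactants: 10
Product: 11 (tert-butyl{[(2S)-2-methylhex-5-en-1-yl]oxy}dimethylsilane)
Conditions: allylMgBr (1.5 equiv), Li₂CuCl₄ (5 mol%), THF, –30 °C to 0 °C.
Reagents that add atoms: allylmagnesium bromide C=CC[Mg]Br (allyl)
Why: Cu-catalysed SN2 coupling of a primary bromide, with no change at the remote stereocentre. The descriptor changes from R to S only because the CIP priorities swap.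

**Step 6**
Reactants: 11
Product: 12 ((4S)-5-(TBSO)-4-methylpentanal)
Conditions: OsO₄ (2 mol%), NaIO₄ (4 equiv), 2,6-lutidine, dioxane/H₂O 3:1, 23 °C.
Reagents that add atoms: sodium periodate [Na+].[O-]I(=O)=O and water O (carbonyl oxygen source)
Why: Lemieux–Johnson cleavage of the monosubstituted alkene; the γ-stereocentre cannot epimerise.

**Step 7**
Reactants: 12
Product: 13 (TBSO-CH₂-CH(Me)-CH₂CH₂-CH=CBr₂, S)
Conditions: CBr₄ (2 equiv), PPh₃ (4 equiv), CH₂Cl₂, 0 °C.
Reagents that add atoms: carbon tetrabromide BrC(Br)(Br)Br (CBr₂)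
Why: Ramirez (Corey–Fuchs) gem-dibromo-olefination.

**Step 8**
Reactants: 13
Product: 14 (tert-butyl{[(2S,5Z)-6-bromo-2-methylhept-5-en-1-yl]oxy}dimethylsilane)
Conditions: MeZnCl (1.1 equiv), Pd(PPh₃)₄ (5 mol%), THF, 23 °C.
Reagents that add atoms: methylzinc chloride C[Zn]Cl (CH₃)
Why: Negishi coupling of a gem-dibromoalkene occurs at the more reactive Br trans to the chain, so Me ends up trans to the chain and the remaining Br cis to it. This fixes the Z geometry of the future trisubstituted alkene.

**Step 9**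
Reactants: 14, 15 ((R)-glycidol)
Product: 16 ((2S,4Z,8S)-9-(TBSO)-4,8-dimethylnon-4-ene-1,2-diol)
Conditions: t-BuLi (2.1 equiv), Et₂O, –78 °C; MgBr₂·OEt₂; then CuI (20 mol%) and (R)-glycidol (1.5 equiv) pre-treated with MeMgCl (1.5 equiv) as its Mg alkoxide, THF, –40 °C to 0 °C.
Reagents that add atoms: none beyond reactant 15
Why: Li–Br exchange and Mg transmetalation occur with retention of the Z geometry. Cu-catalysed SN2 opening at the terminal carbon of the epoxide leaves the glycidol C2 stereocentre untouched. That carbon becomes C5 and is (S) because of the CIP priorities. The new C–C bond is the CH₂–C(Me)= linkage.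

**Step 10**
Reactants: 16
Product: 17 ((2S,4Z,8S)-9-(TBSO)-2-hydroxy-4,8-dimethylnon-4-enoic acid)
Conditions: TEMPO (10 mol%), NaClO₂ (2.5 equiv), NaOCl (2 mol%), MeCN/pH 6.7 phosphate buffer, 35 °C.
Reagents that add atoms: water O (carboxyl oxygen source)
Why: Zhao–Grabowski oxidation is selective for the primary alcohol over the secondary one and leaves the alkene and TBS ether alone at near-neutral pH; C2 is not epimerised.

**Step 11**
Reactants: 17
Product: 18 (methyl ester of 17)
Conditions: TMSCHN₂, MeOH/PhMe, 0 °C.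
Reagents that add atoms: trimethylsilyldiazomethane C[Si](C)(C)[CH-][N+]#N (CH₃)
Why: Mild, non-basic esterification that avoids racemisation.

**Step 12**
Reactants: 18
Product: 19 (methyl (2S,4Z,8S)-2,9-dihydroxy-4,8-dimethylnon-4-enoate)
Conditions: HF·pyridine, THF/pyridine, 0 °C to 23 °C.
Reagents that add atoms: none
Why: Selective removal of the primary TBS ether under buffered acidic conditions.

**Step 13**
Reactants: 19
Product: 20 (methyl (2S,4Z,8S)-2-hydroxy-4,8-dimethyl-9-oxonon-4-enoate)
Conditions: TEMPO (10 mol%), PhI(OAc)₂ (1.2 equiv), CH₂Cl₂, 23 °C.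
Reagents that add atoms: none
Why: Oxoammonium oxidation is chemoselective for the primary alcohol over the deactivated α-hydroxy ester, under neutral conditions that preserve the α-methyl stereocentre.

**Step 14**
Reactants: 20
Product: 21 (methyl (2S,4Z,8S)-2-hydroxy-4,8-dimethyldec-4-en-9-ynoate)
Conditions: dimethyl (1-diazo-2-oxopropyl)phosphonate (1.5 equiv), K₂CO₃ (2 equiv), MeOH, 0 °C to 23 °C.
Reagents that add atoms: Ohira–Bestmann reagent COP(=O)(OC)C(=[N+]=[N-])C(C)=O (supplies the alkyne carbon)
Why: Seyferth–Gilbert homologation under mild Ohira–Bestmann conditions, with little epimerisation of the α-branched aldehyde; C8 stays (S).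

**Step 15**
Reactants: 21, 8
Product: 22 (methyl (2S,4Z,8S,9E,11E)-2-hydroxy-4,8,12-trimethyl-15-[1-(3-methylbutyl)-2-oxo-2,5-dihydro-1H-pyrrol-4-yl]pentadeca-4,9,11-trienoate)
Conditions: Cp₂Zr(H)Cl (2.3 equiv), THF, 23 °C, 30 min; then ZnCl₂ (1.2 equiv); then 8 (0.9 equiv), Pd(PPh₃)₄ (5 mol%), THF, 23 °C, 3 h.
Reagents that add atoms: none (hydride from the Schwartz reagent is H only)
Why: Syn hydrozirconation gives the (E)-alkenylzirconium, and stereoretentive Zr→Zn→Pd Negishi coupling gives the (9E,11E)-diene. The extra equivalent of Schwartz reagent covers the free OH. The stereocentres are not touched.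

**Step 16**
Reactants: 22
Product: 23 (2-propanoyloxy ester of 22)
Conditions: EtCOCl (1.5 equiv), pyridine (3 equiv), DMAP (10 mol%), CH₂Cl₂, 0 °C.
Reagents that add atoms: propionyl chloride CCC(=O)Cl (C₃H₅O)
Why: O-Acylation of the secondary alcohol with retention of configuration.

**Step 17**
Reactants: 23
Product: 24 (target)
Conditions: KOtBu (2.5 equiv), THF, –78 °C to 0 °C, 1 h; then 1 M HCl to pH 2.
Reagents that add atoms: none
Why: Lacey–Dieckmann condensation of the propionate enolate onto the methyl ester closes the five-membered ring and gives the 3-methyltetronate, which is protonated to the 4-hydroxybutenolide. Rapid irreversible ring closure at low temperature outcompetes C5 deprotonation, so (5S) is retained (risk noted below).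

## Compound list
1 | 3-bromofuran | Brc1ccoc1 | starting material
2 | 5-iodopent-1-yne | C#CCCCI | starting material
3 | 3-(pent-4-yn-1-yl)furan | C#CCCCc1ccoc1 | intermediate
4 | 3-[(4E)-5-iodo-4-methylpent-4-en-1-yl]furan | I/C=C(\C)CCCc1ccoc1 | intermediate
5 | 3-methylbutan-1-amine | NCCC(C)C | starting material
6 | 5-hydroxy-4-[(4E)-5-iodo-4-methylpent-4-en-1-yl]furan-2(5H)-one (in situ) | I/C=C(\C)CCCC1=CC(=O)OC1O | intermediate
7 | 5-hydroxy-4-[(4E)-5-iodo-4-methylpent-4-en-1-yl]-1-(3-methylbutyl)-1,5-dihydro-2H-pyrrol-2-one (in situ) | I/C=C(\C)CCCC1=CC(=O)N(CCC(C)C)C1O | intermediate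
8 | 4-[(4E)-5-iodo-4-methylpent-4-en-1-yl]-1-(3-methylbutyl)-1,5-dihydro-2H-pyrrol-2-one | I/C=C(\C)CCCC1=CC(=O)N(CCC(C)C)C1 | intermediate
9 | (2R)-3-bromo-2-methylpropan-1-ol | OC[C@@H](C)CBr | starting material
10 | tert-butyl[(2R)-3-bromo-2-methylpropoxy]dimethylsilane | CC(C)(C)[Si](C)(C)OC[C@@H](C)CBr | intermediate
11 | (5S)-6-(TBSO)-5-methylhex-1-ene | CC(C)(C)[Si](C)(C)OC[C@@H](C)CCC=C | intermediate
12 | (4S)-5-(TBSO)-4-methylpentanal | CC(C)(C)[Si](C)(C)OC[C@@H](C)CCC=O | intermediate
13 | (2S)-6,6-dibromo-1-(TBSO)-2-methylhex-5-ene | CC(C)(C)[Si](C)(C)OC[C@@H](C)CCC=C(Br)Br | intermediate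
14 | (2S,5Z)-6-bromo-1-(TBSO)-2-methylhept-5-ene | CC(C)(C)[Si](C)(C)OC[C@@H](C)CC/C=C(\Br)C | intermediate
15 | (R)-glycidol | OC[C@@H]1CO1 | starting material
16 | (2S,4Z,8S)-9-(TBSO)-4,8-dimethylnon-4-ene-1,2-diol | CC(C)(C)[Si](C)(C)OC[C@@H](C)CC/C=C(\C[C@H](O)CO)C | intermediate
17 | (2S,4Z,8S)-9-(TBSO)-2-hydroxy-4,8-dimethylnon-4-enoic acid | CC(C)(C)[Si](C)(C)OC[C@@H](C)CC/C=C(\C[C@H](O)C(=O)O)C | intermediate
18 | methyl (2S,4Z,8S)-9-(TBSO)-2-hydroxy-4,8-dimethylnon-4-enoate | CC(C)(C)[Si](C)(C)OC[C@@H](C)CC/C=C(\C[C@H](O)C(=O)OC)C | intermediate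
19 | methyl (2S,4Z,8S)-2,9-dihydroxy-4,8-dimethylnon-4-enoate | OC[C@@H](C)CC/C=C(\C[C@H](O)C(=O)OC)C | intermediate
20 | methyl (2S,4Z,8S)-2-hydroxy-4,8-dimethyl-9-oxonon-4-enoate | O=C[C@@H](C)CC/C=C(\C[C@H](O)C(=O)OC)C | intermediate
21 | methyl (2S,4Z,8S)-2-hydroxy-4,8-dimethyldec-4-en-9-ynoate | C#C[C@@H](C)CC/C=C(\C[C@H](O)C(=O)OC)C | intermediate
22 | methyl (2S,4Z,8S,9E,11E)-2-hydroxy-4,8,12-trimethyl-15-[1-(3-methylbutyl)-2-oxo-2,5-dihydro-1H-pyrrol-4-yl]pentadeca-4,9,11-trienoate | COC(=O)[C@@H](O)C/C(C)=C\CC[C@H](C)/C=C/C=C(\C)CCCC1=CC(=O)N(CCC(C)C)C1 | intermediate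
23 | 2-propanoyloxy ester of 22 | COC(=O)[C@@H](OC(=O)CC)C/C(C)=C\CC[C@H](C)/C=C/C=C(\C)CCCC1=CC(=O)N(CCC(C)C)C1 | intermediate
24 | (5S)-4-hydroxy-3-methyl-5-[(2Z,6S,7E,9E)-2,6,10-trimethyl-13-(1-(3-methylbutyl)-2-oxo-2,5-dihydro-1H-pyrrol-4-yl)trideca-2,7,9-trien-1-yl]furan-2(5H)-one | CC1=C(O)[C@H](C/C(C)=C\CC[C@H](C)/C=C/C=C(\C)CCCC2=CC(=O)N(CCC(C)C)C2)OC1=O | target

**Total steps:** 17. **Longest linear sequence:** 14 steps (steps 4 to 17).

**Three steps most likely to fail**
- **Step 3** (one-pot furan-to-pyrrolinone cascade). The hydroxybutenolide regiochemistry may be poor, aminolysis may stall, or the iodide may not survive the acid. Fallback: drop the furan and build the 4-alkylpyrrolin-2-one by ring-closing metathesis of N-isopentyl-N-(2-alkylallyl)acrylamide.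
- **Step 8** (Z-selective mono-methylation of the gem-dibromoalkene). Over-coupling or E/Z scrambling is possible. Fallback: switch to a Still–Gennari/Ando olefination of aldehyde 12 to the Z-2-methyl-enoate, then DIBAL, allylic bromide, and alkylation of an Evans glycolate to set C5.
- **Step 17** (Dieckmann on the fully elaborated substrate). C5 epimerisation or pyrrolinone/diene side reactions are possible. Fallback: O-silylate the α-hydroxy ester and add the lithium enolate of tert-butyl propionate in an intermolecular Claisen, then TBAF and TFA lactonisation to the tetronic acid.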